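At early times the target climbed steeply: in the maple run it stood at 5.4% after 3.00 min, an average slope of 0.0180 /min in fractions of the charge. The maple curve then bent over, reached its highest reading, 12.4%, at 20.0 min, and sank to 9.8% at 40.0 min. The cedar run drew the same shape, with 10.9% and 8.1% at those times. Substrate meanwhile fell close to an exponential, a pseudo-first-order decay: between those two readings I got 0.0302 /min in maple and 0.0319 /min in cedar, so I took dissolved gas as steady.

| flask | substrate | gas phase | remark | time |
|---|---|---|---|---|
| maple | 0.23 M | 16 mM (held) | run made earlier |  |
| cedar | 0.35 M | 16 mM (held) | run made earlier |  |
| flask | 0.46 M | 16 mM (held) |  | 50 min |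

| run | time / min | target / % | substrate / % |
|---|---|---|---|
| maple | 3.00 | 5.4 | 93.3 |
| maple | 6.00 | 8.4 | 86.0 |
| maple | 12.0 | 11.3 | 72.3 |
| maple | 20.0 | 12.4 | 57.3 |
| maple | 40.0 | 9.8 | 31.3 |
| cedar | 3.00 | 4.7 | 93.1 |
| cedar | 6.00 | 7.5 | 86.3 |
| cedar | 12.0 | 10.0 | 71.3 |
| cedar | 20.0 | 10.9 | 55.3 |
| cedar | 40.0 | 8.1 | 29.2 |

(standard deviation of a reading: 0.3 percentage points)

- percentages count the substrate that a species holds: one side product counts as two
- at the start none of the gas is dissolved
- what may be going on: gas phase <-> dissolved gas; substrate + dissolved gas -> target; dissolved gas + target -> over-reacted product; substrate + target -> side product; 2 dissolved gas -> self-condensation product; dissolved gas -> decomposed reagent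

* how much target there is at 50 min, in percent of the substrate charged
* the change that raises the amount of target at 50 min, in percent of the substrate charged most ("none" if none brings more than 2 percentage points) (spring / dusk / none)
* amount of target at 50 min, in percent of the substrate charged, after dusk

- spring: doubling the transfer coefficient of the gas phase, all else as stated
- dusk: doubling the saturation concentration of gas phase, all else as stated

On the falling branch I let target trail substrate. If dissolved gas stays steady, target is made in proportion to substrate and lost both to gas and to substrate, and its making and loss nearly balance, then the tail ratio of substrate to target rises in a straight line with the substrate concentration of that moment. Maple's last reading gave a ratio of 3.19 at 0.0720 M, and cedar's gave 3.60 at 0.102 M. The slope, 13.6 /M, a reading with the scatter of those runs in it, I called the substrate penalty: the rise of the tail ratio per unit of substrate present. The line meets zero substrate at 2.21.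

Carrying cedar's exponential on to 50 min, I expected 21.2% of substrate in the flask, which is 0.0976 M. The line then gave a ratio of 3.54 and target at 5.99%.

The forecast said 5.5%, 3.6% after dusk, and none for the best change, holding that “Dusk roughly doubles gas, which speeds formation and over-reaction alike.” My figure stood higher than its 5.5%.

The flask gave 6.12%, and 3.35% after dusk; the best change was none, since spring moved target by −0.29 percentage points and dusk by −2.8 points.

    gas phase ⇌ dissolved gas, rate k1*(csat - [dissolved gas]) (kL = 5.80 /min)
    substrate + dissolved gas → target (k = 1.70 /M/min)
    dissolved gas + target → over-reacted product (k = 5.20 /M/min)
    substrate + target → side product (k = 0.270 /M/min)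
    2 dissolved gas → self-condensation product (k = 21.0 /M/min)
    dissolved gas → decomposed reagent (k = 0.320 /min)

Over-reaction and the step of substrate with target act together as part of what holds this flask down: without the first, target reads 17.1%, without the second 15.0%. In my reckoning the penalty stands for the second. With the flask's 21.0% of substrate, the line gives 5.95%. The neighbour flask charged with 0.18 M kept 24.7%, which is 0.0444 M, so the line gives a ratio of 2.82 and target at 8.75%; that flask held 9.02%.

Readings and results stem from a simulated flask on assumed constants; noise was put on by code.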